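The data come from a simulation on assumed constants; noise was put on by code.

The meeting decided to reckon the flask by the catalyst that outlasts the impurity, not by the catalyst charged.

the same everywhere: left-handed substrate 10 mM; right-handed substrate 10 mM; impurity 8.6 µM
- Tuesday's: partner 15 mM; free catalyst 25 µM; run made earlier
- Sunday's: partner 15 mM; free catalyst 100 µM; run made earlier
- Monday's: partner 22 mM; free catalyst 50 µM; run made earlier
- flask: partner 15.0 mM; free catalyst 50 µM; time 2.0 min

| run | time / s | right-handed substrate / % | left-handed substrate / % | left-handed product / % |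
|---|---|---|---|---|
| Tuesday's | 10.0 | 49.8 | 23.4 | 24.5 |
| Tuesday's | 25.0 | 48.0 | 14.3 | 34.6 |
| Tuesday's | 40.0 | 49.5 | 11.3 | 38.3 |
| Tuesday's | 60.0 | 47.2 | 8.6 | 40.7 |
| Tuesday's | 90.0 | 46.6 | 7.1 | 41.4 |
| Sunday's | 10.0 | 43.7 | 4.0 | 45.9 |
| Sunday's | 15.0 | 45.5 | 2.5 | 48.5 |
| Sunday's | 25.0 | 44.1 | 1.0 | 49.3 |
| Sunday's | 50.0 | 41.2 | 0 | 49.5 |
| Sunday's | 90.0 | 39.6 | 0 | 48.7 |
| Monday's | 10.0 | 46.5 | 4.2 | 44.6 |
| Monday's | 15.0 | 44.3 | 0.7 | 47.7 |
| Monday's | 25.0 | 44.8 | 1.3 | 47.9 |
| Monday's | 50.0 | 43.2 | 0 | 49.8 |
| Monday's | 90.0 | 39.1 | 1.0 | 49.5 |

(readings scatter by 1 percentage point)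

- free catalyst is single-handed; left-handed substrate and right-handed substrate are mirror images of each other, charged as a racemate, each of them at the stated concentration

1. whether the excess of right-handed substrate over left-handed substrate among what is left of the two reaches 90% by 2.0 min (no / yes)
2. the highest excess of right-handed substrate over left-handed substrate among what is left of the two up to 2.0 min

The first speaker proposed counting the impurity as taking its equal of free catalyst at the outset. For the flask that leaves 41.4 µM, and she named this the working catalyst, c(free catalyst) less c(impurity). Tuesday's run, at the same partner charge, had 16.4 µM.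

A second member put the question as a logarithm. An excess of 90% needs the natural logarithm of right-handed over left-handed substrate to reach 2.94, and Tuesday's last reading gives 1.88. He assumed that this logarithm grows in proportion to working catalyst. On that assumption his estimate for the flask is 4.75, more than needed, which corresponds to an excess of 98.3%.

The forecast, from a selectivity of about 25, answered yes with a top of 94%, lower than the second member's figure, and its words were “yes, though narrowly”.

The flask answers yes, with a top excess of 96.0%, above the forecast and below the second member's figure.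

    free catalyst + impurity → spent catalyst B (k = 2.50 × 10⁵ L mol⁻¹ s⁻¹)
    partner + free catalyst + left-handed substrate → free catalyst + left-handed product (k = 5.00 × 10⁵ L² mol⁻² s⁻¹)
    partner + free catalyst → spent catalyst A (k = 0.520 L mol⁻¹ s⁻¹)
    2 partner → homo dimer (k = 2.00 L mol⁻¹ s⁻¹)
    partner + free catalyst + right-handed substrate → free catalyst + right-handed product (k = 18000 L² mol⁻² s⁻¹)

In the flask the wanted excess is reached at 0.795 min. At 2.00 min the flask's spent catalyst B holds 17.2% of the catalyst charged, the share subtracted in its working catalyst, 82.8% of its charge, while free catalyst holds 74.4% and spent catalyst A 8.37%. Tuesday's run, with 16.4 µM of working catalyst, 65.6% of its charge, shows an excess of 73.6% in its last reading at 90.0 s.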